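**Plan**
- Retrosynthesis, in order: (1) quinone to hydroquinone 21 (oxidation level); (2) the six-membered ring is cut between C3 (the CH next to the furyl-bearing C2) and C4 (the carbonyl carbon remote from the furan), giving a dienylketene that folds back into 4-hydroxy-4-alkenylcyclobutenone 18; (3) C1–C2 is cut to cyclobut-3-ene-1,2-dione and a 1-(furan-2-yl)ethenyl metal; (4) ester C–O; (5) acyl carbon–furan C4 bond.
- Enabling feature: quinone atoms C4(=O)–C5H=C6H–C1(=O) are an unsubstituted cis-enedione, i.e. a ring-opened cyclobutenedione, and C2(furyl)=C3H is a 1,1-disubstituted vinyl group on furan C2. The hydroquinone tautomer of this ring is therefore the 6π-closure product of ketene carbon C4 onto methylene carbon C3.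
- Forward: the furan ring is bought (4-bromofuran-2-carbaldehyde); the side chain is joined at furan C4; the aldehyde is turned into the 1-iodoethenyl group; the four-membered ring is attached; the carbocyclic six-membered ring is formed last from it and then oxidised.
- Helpers: the temporary four-membered ring (consumed in the key step) and the hydroquinone oxidation level (removed in the last step).
- Stereochemistry: the single (S) stereocentre comes from a CBS reduction of ketone 7 with the (R)-oxazaborolidine; esterification retains it and no later step acts at it.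

Key step: step 10

Assumption: reagents named without a number are commercial; compound 18 is formed and used as a mixture of the two epimers at the ring carbinol carbon, which becomes sp2 in step 10.

**Step 1**
Reactants: 1 4-bromofuran-2-carbaldehyde
Product: 2 4-bromo-2-ethynylfuran
Conditions: dimethyl (1-diazo-2-oxopropyl)phosphonate (1.2 equiv), K2CO3 (2 equiv), MeOH, 0 °C to rt
Reagents that add atoms: dimethyl (1-diazo-2-oxopropyl)phosphonate, CC(=O)C(=[N+]=[N-])P(=O)(OC)OC
Why: Ohira–Bestmann (Seyferth–Gilbert) homologation, in which methanolysis of the reagent gives the dimethyl (diazomethyl)phosphonate anion that converts the aldehyde through an alkylidene carbene into the terminal alkyne, under conditions that should leave the furyl bromide untouched.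

**Step 2**
Reactants: 3 4-methylpent-3-enoic acid
Product: 5 N-methoxy-N,4-dimethylpent-3-enamide, via acyl imidazole 4 (not isolated)
Conditions: 1,1'-carbonyldiimidazole (1.1 equiv), CH2Cl2, rt; then MeNHOMe·HCl (1.2 equiv), rt
Reagents that add atoms: N,O-dimethylhydroxylamine hydrochloride, CNOC.Cl; 1,1'-carbonyldiimidazole, O=C(n1ccnc1)n1ccnc1 (imidazolyl group of 4 only)
Why: Carbonyldiimidazole activation followed by aminolysis is a standard Weinreb amide synthesis and is mild enough to keep the β,γ-double bond out of conjugation.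

**Step 3**
Reactants: 2 4-bromo-2-ethynylfuran; 5 N-methoxy-N,4-dimethylpent-3-enamide
Product: 7 1-(5-ethynylfuran-3-yl)-4-methylpent-3-en-1-one, via dilithiated furan 6 (not isolated)
Conditions: MeLi (1.0 equiv), THF, −78 °C; n-BuLi (1.05 equiv), −78 °C; then 5 (1.1 equiv), −78 °C; sat. aq. NH4Cl at −78 °C
Reagents that add atoms: methyllithium, [Li]C; n-butyllithium, [Li]CCCC (lithium atoms of 6 only)
Why: Weinreb ketone synthesis, in which methyllithium first masks the acidic alkyne C–H as the acetylide so that the furyllithium formed by the following bromine–lithium exchange is not quenched, and this 3-furyllithium should acylate on the amide at −78 °C through a stable chelated tetrahedral intermediate while the lithium acetylide stays inert.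

**Step 4**
Reactants: 7 1-(5-ethynylfuran-3-yl)-4-methylpent-3-en-1-one
Product: 8 (1S)-1-(5-ethynylfuran-3-yl)-4-methylpent-3-en-1-ol
Conditions: (R)-Me-CBS oxazaborolidine [(3aR)-1-methyl-3,3-diphenyltetrahydro-1H,3H-pyrrolo[1,2-c][1,3,2]oxazaborole] (0.2 equiv), catecholborane (1.8 equiv), toluene, −78 °C; aq. NaOH work-up
Reagents that add atoms: none
Why: Corey–Bakshi–Shibata reduction, in which the (R)-oxazaborolidine binds the ketone anti to the larger 3-furyl group and delivers hydride to the face that gives the (S)-alcohol (the sense known for aryl alkyl ketones), while catecholborane at −78 °C should not hydroborate the alkyne or the trisubstituted alkene.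

**Step 5**
Reactants: 8 (1S)-1-(5-ethynylfuran-3-yl)-4-methylpent-3-en-1-ol
Product: 10 (1S)-1-[5-(1-iodoethenyl)furan-3-yl]-4-methylpent-3-en-1-ol, via alkenylalane 9 (not isolated)
Conditions: i-Bu2AlH (2.3 equiv), NiCl2[Ph2P(CH2)3PPh2] (3 mol%), THF, 0 to 22 °C; then N-iodosuccinimide (1.2 equiv), −78 to 0 °C; aq. Rochelle salt
Reagents that add atoms: N-iodosuccinimide, O=C1CCC(=O)N1I; diisobutylaluminium hydride, CC(C)C[AlH]CC(C)C (aluminium groups of 9 only)
Why: Nickel-catalysed hydroalumination of aryl-type terminal alkynes with this bisphosphine ligand places aluminium on the internal (α) carbon, and iodinolysis of the C–Al bond should give the 1-iodoethenyl group, the first equivalent of hydride only converting the alcohol into its aluminium alkoxide.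

**Step 6**
Reactants: 10 (1S)-1-[5-(1-iodoethenyl)furan-3-yl]-4-methylpent-3-en-1-ol; 11 3-methylbut-2-enoic acid
Product: 12 (1S)-1-[5-(1-iodoethenyl)furan-3-yl]-4-methylpent-3-en-1-yl 3-methylbut-2-enoate
Conditions: 11 (1.5 equiv), DCC (1.5 equiv), DMAP (0.1 equiv), CH2Cl2, 0 °C to rt, dark
Reagents that add atoms: none
Why: Steglich esterification acylates the secondary alcohol at oxygen, so the (S)-configuration is retained, and the neutral conditions should tolerate the alkenyl iodide and the furan.

**Step 7**
Reactants: 13 1,2-bis(trimethylsilyloxy)cyclobut-1-ene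
Product: 14 cyclobutane-1,2-dione
Conditions: Br2 (1.0 equiv), pentane, −60 °C to rt
Reagents that add atoms: none
Why: Bromine oxidises the enediol bis(silyl ether) to the 1,2-diketone with loss of two equivalents of bromotrimethylsilane, a standard preparation of this dione.

**Step 8**
Reactants: 14 cyclobutane-1,2-dione
Product: 16 cyclobut-3-ene-1,2-dione, via 3-bromocyclobutane-1,2-dione 15 (not isolated)
Conditions: Br2 (1.0 equiv), CH2Cl2, −20 °C; then i-Pr2NEt (2.1 equiv), −40 to 0 °C; short silica pad, used at once
Reagents that add atoms: bromine, BrBr (bromine atom of 15 only)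
Why: α-Bromination of the enolisable diketone followed by E1cB loss of HBr with a hindered amine (bromination–dehydrobromination) should introduce the ring double bond in conjugation with both carbonyl groups; no stereocentre remains in the product.

**Step 9**
Reactants: 12 (1S)-1-[5-(1-iodoethenyl)furan-3-yl]-4-methylpent-3-en-1-yl 3-methylbut-2-enoate; 16 cyclobut-3-ene-1,2-dione
Product: 18 (1S)-1-{5-[1-(1-hydroxy-4-oxocyclobut-2-en-1-yl)ethenyl]furan-3-yl}-4-methylpent-3-en-1-yl 3-methylbut-2-enoate (both epimers at the ring carbinol carbon), via alkenylmagnesium chloride 17 (not isolated)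
Conditions: i-PrMgCl·LiCl (1.1 equiv), THF, −40 °C; then cannulated into 16 (1.5 equiv), THF, −78 °C; sat. aq. NH4Cl
Reagents that add atoms: isopropylmagnesium chloride–lithium chloride, CC(C)[Mg]Cl.[Li+].[Cl-] (MgCl group of 17 only)
Why: Iodine–magnesium exchange with the turbo Grignard reagent at low temperature is known to tolerate ester groups, and the alkenylmagnesium should add 1,2 to one of the two equivalent, strained carbonyl groups of the symmetrical dione (inverse addition to excess dione against double addition), as in the usual synthesis of 4-hydroxycyclobutenones; the new quaternary centre forms unselectively, which is immaterial.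

**Step 10**
Reactants: 18 (1S)-1-{5-[1-(1-hydroxy-4-oxocyclobut-2-en-1-yl)ethenyl]furan-3-yl}-4-methylpent-3-en-1-yl 3-methylbut-2-enoate
Product: 21 (1S)-1-[5-(2,5-dihydroxyphenyl)furan-3-yl]-4-methylpent-3-en-1-yl 3-methylbut-2-enoate, via dienylketene 19 (not isolated), via cyclohexa-2,4-dienone 20 (not isolated)
Conditions: degassed toluene (0.01 M), 110 °C, argon
Reagents that add atoms: none
Why: Heating should open the cyclobutenone by a conrotatory 4π-electrocyclic ring opening in which the donor hydroxyl group turns outward and the 1-(furyl)ethenyl group turns inward, giving the (3E)-dienylketene 19. The ketene carbon and the terminal methylene carbon then bond in a thermal disrotatory 6π-electrocyclisation, which is the mode in which the six-membered ring closes, giving cyclohexa-2,4-dienone 20, whose enolisation to the aromatic hydroquinone 21 makes the sequence irreversible. The closest known reaction type is the Moore rearrangement of 4-alkenyl-4-hydroxycyclobut-2-enones to hydroquinones. No stereocentre is created: the ring carbinol carbon of 18 becomes sp2, so both epimers converge, and the (S)-centre of the side chain is remote and untouched under neutral conditions. The step needs outward rotation of the hydroxyl group (otherwise it would add to the ketene and give a butenolide) and closure at the methylene carbon; the first is secured by the strong torquoselectivity of oxygen donors at C-4, the second because closure onto furan C-3 would need a seven-membered transition state. High dilution and exclusion of air should suppress ketene dimerisation and premature oxidation.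

**Step 11**
Reactants: 21 (1S)-1-[5-(2,5-dihydroxyphenyl)furan-3-yl]-4-methylpent-3-en-1-yl 3-methylbut-2-enoate
Product: 22 (1S)-1-[5-(3,6-dioxocyclohexa-1,4-dien-1-yl)furan-3-yl]-4-methylpent-3-en-1-yl 3-methylbut-2-enoate
Conditions: Ag2O (3 equiv), Na2SO4, Et2O, rt, dark
Reagents that add atoms: none
Why: Ag2O is a mild neutral oxidant that should convert the hydroquinone to the 1,4-benzoquinone without touching the furan, the trisubstituted alkenes or the ester.

**Compound list**
1 | 4-bromofuran-2-carbaldehyde | O=Cc1cc(Br)co1 | starting material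
2 | 4-bromo-2-ethynylfuran | C#Cc1cc(Br)co1 | intermediate
3 | 4-methylpent-3-enoic acid | CC(C)=CCC(=O)O | starting material
4 | 1-(1H-imidazol-1-yl)-4-methylpent-3-en-1-one | CC(C)=CCC(=O)n1ccnc1 | intermediate
5 | N-methoxy-N,4-dimethylpent-3-enamide | CC(C)=CCC(=O)N(C)OC | intermediate
6 | 4-lithio-2-(lithioethynyl)furan | [Li]C#Cc1cc([Li])co1 | intermediate
7 | 1-(5-ethynylfuran-3-yl)-4-methylpent-3-en-1-one | CC(C)=CCC(=O)c1coc(C#C)c1 | intermediate
8 | (1S)-1-(5-ethynylfuran-3-yl)-4-methylpent-3-en-1-ol | CC(C)=CC[C@H](O)c1coc(C#C)c1 | intermediate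
9 | diisobutylaluminium (1S)-1-{5-[1-(diisobutylalumanyl)ethenyl]furan-3-yl}-4-methylpent-3-en-1-olate | CC(C)=CC[C@H](O[Al](CC(C)C)CC(C)C)c1coc(C(=C)[Al](CC(C)C)CC(C)C)c1 | intermediate
10 | (1S)-1-[5-(1-iodoethenyl)furan-3-yl]-4-methylpent-3-en-1-ol | CC(C)=CC[C@H](O)c1coc(C(I)=C)c1 | intermediate
11 | 3-methylbut-2-enoic acid | CC(C)=CC(=O)O | starting material
12 | (1S)-1-[5-(1-iodoethenyl)furan-3-yl]-4-methylpent-3-en-1-yl 3-methylbut-2-enoate | CC(C)=CC[C@H](OC(=O)C=C(C)C)c1coc(C(I)=C)c1 | intermediate
13 | 1,2-bis(trimethylsilyloxy)cyclobut-1-ene | C[Si](C)(C)OC1=C(O[Si](C)(C)C)CC1 | starting material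
14 | cyclobutane-1,2-dione | O=C1CCC1=O | intermediate
15 | 3-bromocyclobutane-1,2-dione (racemic) | O=C1CC(Br)C1=O | intermediate
16 | cyclobut-3-ene-1,2-dione | O=C1C=CC1=O | intermediate
17 | chloro(1-{4-[(1S)-4-methyl-1-(3-methylbut-2-enoyloxy)pent-3-en-1-yl]furan-2-yl}ethenyl)magnesium | CC(C)=CC[C@H](OC(=O)C=C(C)C)c1coc(C(=C)[Mg]Cl)c1 | intermediate
18 | (1S)-1-{5-[1-(1-hydroxy-4-oxocyclobut-2-en-1-yl)ethenyl]furan-3-yl}-4-methylpent-3-en-1-yl 3-methylbut-2-enoate (both epimers at the ring carbinol carbon) | CC(C)=CC[C@H](OC(=O)C=C(C)C)c1coc(C(=C)C2(O)C=CC2=O)c1 | intermediate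
19 | (1S)-1-{5-[(3E)-3-hydroxy-6-oxohexa-1,3,5-trien-2-yl]furan-3-yl}-4-methylpent-3-en-1-yl 3-methylbut-2-enoate | CC(C)=CC[C@H](OC(=O)C=C(C)C)c1coc(C(=C)/C(O)=C\C=C=O)c1 | intermediate
20 | (1S)-1-[5-(2-hydroxy-5-oxocyclohexa-1,3-dien-1-yl)furan-3-yl]-4-methylpent-3-en-1-yl 3-methylbut-2-enoate | CC(C)=CC[C@H](OC(=O)C=C(C)C)c1coc(C2=C(O)C=CC(=O)C2)c1 | intermediate
21 | (1S)-1-[5-(2,5-dihydroxyphenyl)furan-3-yl]-4-methylpent-3-en-1-yl 3-methylbut-2-enoate | CC(C)=CC[C@H](OC(=O)C=C(C)C)c1coc(-c2cc(O)ccc2O)c1 | intermediate
22 | (1S)-1-[5-(3,6-dioxocyclohexa-1,4-dien-1-yl)furan-3-yl]-4-methylpent-3-en-1-yl 3-methylbut-2-enoate | CC(C)=CC[C@H](OC(=O)C=C(C)C)c1coc(C2=CC(=O)C=CC2=O)c1 | target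

**Step count**
Total: 11 steps. Longest linear sequence: 8 steps (steps 1, 3, 4, 5, 6, 9, 10, 11).

**Steps most likely to fail**

1. Step 9. The iodine–magnesium exchange may be too slow at the temperature at which the ester survives, so that acyl attack or protonation of the alkenylmagnesium competes; the enedione may also suffer conjugate or double addition. The fallback sets out from 10 and comes back at 21, and it leaves the ester out until the ring is formed. Alcohol 10 with t-BuLi (3.1 equiv, Et2O, −78 °C) should give the lithium alkoxide and alkenyllithium in one species, lithium (1S)-1-[5-(1-lithioethenyl)furan-3-yl]-4-methylpent-3-en-1-olate F1. Addition of F1 to 16 at −78 °C should give the diol 4-hydroxy-4-(1-{4-[(1S)-1-hydroxy-4-methylpent-3-en-1-yl]furan-2-yl}ethenyl)cyclobut-2-en-1-one F2. Heating F2 in degassed toluene at 110 °C should lead, through the dienylketene (3E)-4-hydroxy-5-{4-[(1S)-1-hydroxy-4-methylpent-3-en-1-yl]furan-2-yl}hexa-1,3,5-trien-1-one F3 and 4-hydroxy-5-{4-[(1S)-1-hydroxy-4-methylpent-3-en-1-yl]furan-2-yl}cyclohexa-2,4-dien-1-one F4, to the triol 2-{4-[(1S)-1-hydroxy-4-methylpent-3-en-1-yl]furan-2-yl}benzene-1,4-diol F5. Exhaustive Steglich acylation of F5 with 11 (3.5 equiv, DCC, DMAP, CH2Cl2, argon) should give 2-{4-[(1S)-4-methyl-1-(3-methylbut-2-enoyloxy)pent-3-en-1-yl]furan-2-yl}-1,4-phenylene bis(3-methylbut-2-enoate) F6. Pyrrolidine (2.2 equiv, CH2Cl2, 0 °C) should then remove only the two aryl esters by aminolysis, which is far faster at aryl esters than at the hindered secondary alkyl ester, and give 21.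

2. Step 8. Over-bromination, or decomposition of the electrophilic enedione by the amine base, may leave no usable dione. The fallback sets out from 14 and comes back at 16, and it replaces the base-induced elimination by a neutral syn-elimination. PhSeCl (EtOAc, rt) should selenenylate the diketone through its enol to 3-(phenylselanyl)cyclobutane-1,2-dione F7. Ozone (CH2Cl2, −78 °C) should oxidise it to the selenoxide 3-(benzeneseleninyl)cyclobutane-1,2-dione F8, which on warming to 0 °C should eliminate to 16 without any base.

3. Step 5. Incomplete α-regioselectivity of the hydroalumination, iodination of the free furan α-position, or loss of the labile iodoalkene on isolation may occur. The fallback sets out from 8 and comes back at 10, and it builds the iodoalkene from a methyl ketone instead. Gold-catalysed Markovnikov hydration of the alkyne (Ph3PAuNTf2, 2 mol%, aqueous 1,4-dioxane, 60 °C) should give 1-{4-[(1S)-1-hydroxy-4-methylpent-3-en-1-yl]furan-2-yl}ethan-1-one F9. Hydrazine hydrate (EtOH, Et3N, rt) should give its hydrazone F10. Iodine with 1,1,3,3-tetramethylguanidine (THF, 0 °C; Barton vinyl iodide synthesis) should then give 10.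

**Further compounds**
F1 | step 9 | lithium (1S)-1-[5-(1-lithioethenyl)furan-3-yl]-4-methylpent-3-en-1-olate | CC(C)=CC[C@H](O[Li])c1coc(C(=C)[Li])c1
F2 | step 9 | 4-hydroxy-4-(1-{4-[(1S)-1-hydroxy-4-methylpent-3-en-1-yl]furan-2-yl}ethenyl)cyclobut-2-en-1-one (both epimers at the ring carbinol carbon) | CC(C)=CC[C@H](O)c1coc(C(=C)C2(O)C=CC2=O)c1
F3 | step 9 | (3E)-4-hydroxy-5-{4-[(1S)-1-hydroxy-4-methylpent-3-en-1-yl]furan-2-yl}hexa-1,3,5-trien-1-one | CC(C)=CC[C@H](O)c1coc(C(=C)/C(O)=C\C=C=O)c1
F4 | step 9 | 4-hydroxy-5-{4-[(1S)-1-hydroxy-4-methylpent-3-en-1-yl]furan-2-yl}cyclohexa-2,4-dien-1-one | CC(C)=CC[C@H](O)c1coc(C2=C(O)C=CC(=O)C2)c1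
F5 | step 9 | 2-{4-[(1S)-1-hydroxy-4-methylpent-3-en-1-yl]furan-2-yl}benzene-1,4-diol | CC(C)=CC[C@H](O)c1coc(-c2cc(O)ccc2O)c1
F6 | step 9 | 2-{4-[(1S)-4-methyl-1-(3-methylbut-2-enoyloxy)pent-3-en-1-yl]furan-2-yl}-1,4-phenylene bis(3-methylbut-2-enoate) | CC(C)=CC[C@H](OC(=O)C=C(C)C)c1coc(-c2cc(OC(=O)C=C(C)C)ccc2OC(=O)C=C(C)C)c1
F7 | step 8 | 3-(phenylselanyl)cyclobutane-1,2-dione | O=C1CC([Se]c2ccccc2)C1=O
F8 | step 8 | 3-(benzeneseleninyl)cyclobutane-1,2-dione | O=C1CC([Se](=O)c2ccccc2)C1=O
F9 | step 5 | 1-{4-[(1S)-1-hydroxy-4-methylpent-3-en-1-yl]furan-2-yl}ethan-1-one | CC(C)=CC[C@H](O)c1coc(C(C)=O)c1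
F10 | step 5 | 1-{4-[(1S)-1-hydroxy-4-methylpent-3-en-1-yl]furan-2-yl}ethan-1-one hydrazone | CC(C)=CC[C@H](O)c1coc(C(C)=NN)c1
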